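**Plan**

- Retrosynthetic cuts, in order: the exocyclic C7=C8 alkene of bromovulone I goes back to a C7 silyloxy leaving group; the ring bond C8–C12 is opened to a 3-bromo-2,5-disubstituted furylcarbinol; then C8–C9 (furyllithium + aldehyde), C13–C14 (furfuryl bromide + heptynyl Grignard) and C5=C6 (Wittig) are cut.
- Enabling feature: the ring C8–C9(=O)–C10(Br)=C11(H)–C12(OH) is a 4-hydroxy-4-alkylcyclopent-2-enone that maps atom for atom onto the furan (furan O → ketone O at C9, furan C2–C5 → C9–C12, carbinol carbon → C8).
- Forward order: the bromofuran carrying the Z-octenyl chain (steps 1–4) and the C1–C8 α-silyloxy aldehyde (steps 5–9) are joined at C8–C9 (step 10); the only ring closes in step 11 with bromine, carbinol and both chains in place; steps 12–13 convert C7–O into the 7E alkene.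
- Stereochemistry: C7 (S) comes from (R)-glyceraldehyde acetonide and steers the conrotatory closure that sets C12 (C8 is set with it and erased later); 5Z comes from the Wittig reaction, 14Z from Lindlar reduction, 7E from the elimination.

Key step: step 11

Assumption: the 7S silyloxy centre is taken to direct C8–C12 bonding anti to the C7–C6 bond (C7–H near the enol C–O), which gives the C12 configuration of the target; if the opposite sense were found, the same route from (S)-2,2-dimethyl-1,3-dioxolane-4-carbaldehyde would deliver it.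

**Route**

Step 1
Reactants: 1 4-bromofuran-2-carbaldehyde
Product: 2 (4-bromofuran-2-yl)methanol
Conditions: NaBH4, MeOH, 0 °C
Reagents that add atoms: none
Why: Borohydride reduction of an aromatic aldehyde is chemoselective and leaves the ring C–Br bond untouched.

Step 2
Reactants: 2 (4-bromofuran-2-yl)methanol
Product: 3 4-bromo-2-(bromomethyl)furan
Conditions: PBr3, Et2O, 0 °C; crude solution used at once
Reagents that add atoms: phosphorus tribromide, BrP(Br)Br
Why: Alcohol-to-bromide substitution through the bromophosphite (SN2) is standard for furfuryl alcohols, and the electron-withdrawing ring bromine should temper the usual lability of furfuryl bromides.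

Step 3
Reactants: 3 4-bromo-2-(bromomethyl)furan; 4 hept-1-yne
Product: 6 4-bromo-2-(oct-2-yn-1-yl)furan, via hept-1-ynylmagnesium bromide 5 (not isolated)
Conditions: 4, EtMgBr, THF, 0 → 40 °C; then CuBr·SMe2 (5 mol %), 3, 0 °C → rt
Reagents that add atoms: none
Why: Copper-catalysed alkylation of an alkynyl Grignard reagent with a benzylic-type bromide, the usual entry to skipped enynes, should form C13–C14 by SN2 substitution without touching the furyl bromide.

Step 4
Reactants: 6 4-bromo-2-(oct-2-yn-1-yl)furan
Product: 7 4-bromo-2-[(Z)-oct-2-en-1-yl]furan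
Conditions: H2 (1 atm), Pd/CaCO3 poisoned with Pb(OAc)2 (Lindlar catalyst), quinoline, hexane, rt
Reagents that add atoms: none
Why: Lindlar semi-hydrogenation adds hydrogen syn and stops at the Z alkene (C14=C15), and the quinoline-poisoned catalyst is not expected to hydrogenolyse the furyl bromide.

Step 5
Reactants: 8 (4-carboxybutyl)triphenylphosphonium bromide; 9 (R)-2,2-dimethyl-1,3-dioxolane-4-carbaldehyde
Product: 11 (5Z)-6-[(4S)-2,2-dimethyl-1,3-dioxolan-4-yl]hex-5-enoic acid, via carboxylate ylide 10 (not isolated)
Conditions: 8, NaN(SiMe3)2 (2.1 equiv), THF, 0 °C; then 9, −78 °C → rt; 1 M HCl to pH 4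
Reagents that add atoms: none
Why: Wittig olefination with a non-stabilised ylide under lithium-free conditions should give the Z alkene (C5=C6), and the low temperature keeps the α-alkoxy aldehyde from epimerising, so its stereocentre becomes C7 unchanged.

Step 6
Reactants: 11 (5Z)-6-[(4S)-2,2-dimethyl-1,3-dioxolan-4-yl]hex-5-enoic acid
Product: 12 methyl (5Z,7S)-7,8-dihydroxyoct-5-enoate
Conditions: p-TsOH·H2O (cat.), MeOH, rt
Reagents that add atoms: methanol, CO
Why: Acid-catalysed methanolysis combines Fischer esterification with acetonide cleavage in one operation, the water released by esterification serving to hydrolyse the ketal.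

Step 7
Reactants: 12 methyl (5Z,7S)-7,8-dihydroxyoct-5-enoate
Product: 13 methyl (5Z,7S)-7,8-bis[(tert-butyldimethylsilyl)oxy]oct-5-enoate
Conditions: TBSCl (2.5 equiv), imidazole, DMF, rt
Reagents that add atoms: tert-butyldimethylsilyl chloride, CC(C)(C)[Si](C)(C)Cl
Why: Standard imidazole-promoted silylation protects both hydroxyls without affecting the ester or the Z alkene.

Step 8
Reactants: 13 methyl (5Z,7S)-7,8-bis[(tert-butyldimethylsilyl)oxy]oct-5-enoate
Product: 14 methyl (5Z,7S)-7-[(tert-butyldimethylsilyl)oxy]-8-hydroxyoct-5-enoate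
Conditions: HF·pyridine, pyridine, THF, 0 °C
Reagents that add atoms: none
Why: Selective desilylation with buffered HF·pyridine cleaves the unhindered primary silyl ether well before the secondary one, freeing only C8–OH.

Step 9
Reactants: 14 methyl (5Z,7S)-7-[(tert-butyldimethylsilyl)oxy]-8-hydroxyoct-5-enoate
Product: 15 methyl (5Z,7S)-7-[(tert-butyldimethylsilyl)oxy]-8-oxooct-5-enoate
Conditions: Dess–Martin periodinane, pyridine, CH2Cl2, 0 °C → rt
Reagents that add atoms: none
Why: Dess–Martin oxidation gives the aldehyde under near-neutral conditions that should neither epimerise the α-silyloxy centre nor move the β,γ-alkene into conjugation.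

Step 10
Reactants: 7 4-bromo-2-[(Z)-oct-2-en-1-yl]furan; 15 methyl (5Z,7S)-7-[(tert-butyldimethylsilyl)oxy]-8-oxooct-5-enoate
Product: 17 methyl (5Z,7S)-8-[3-bromo-5-[(Z)-oct-2-en-1-yl]furan-2-yl]-7-[(tert-butyldimethylsilyl)oxy]-8-hydroxyoct-5-enoate (mixture of C8 epimers), via lithiated bromofuran 16 (not isolated)
Conditions: 7, LiN(i-Pr)2 (1.05 equiv), THF, −78 °C; then 15, −78 °C; sat. aq. NH4Cl
Reagents that add atoms: none
Why: Ortho-lithiation of a 3-bromofuran by the amide base occurs at the α-carbon flanked by oxygen and bromine, and the furyllithium adds 1,2 to the aldehyde far faster than to the methyl ester, forming C8–C9; the C8 configuration is left uncontrolled because step 11 erases it.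

Step 11
Reactants: 17 methyl (5Z,7S)-8-[3-bromo-5-[(Z)-oct-2-en-1-yl]furan-2-yl]-7-[(tert-butyldimethylsilyl)oxy]-8-hydroxyoct-5-enoate
Product: 19 methyl (5Z,7S)-7-[(1S,2S)-4-bromo-2-hydroxy-2-[(Z)-oct-2-en-1-yl]-5-oxocyclopent-3-en-1-yl]-7-[(tert-butyldimethylsilyl)oxy]hept-5-enoate (C8 side chain trans to the C12 hydroxyl), via ring-opened hydroxy dienone 18 (not isolated)
Conditions: Dy(OTf)3 (10 mol %), t-BuOH/H2O (5:1), 70 °C
Reagents that add atoms: water, O
Why: Proposed new method: Dy(OTf)3 in wet t-BuOH ionises the C8 carbinol of 17 to a furfuryl cation, water adds at the octenyl-bearing furan carbon (C12), the hemiketal opens to the hydroxy dienone 18, and its O-protonated form, a pentadienyl cation spanning C8–C12, closes thermally to form C8–C12, the furan oxygen becoming the C9 carbonyl and the added water the C12 hydroxyl. The closest known reaction type is the Piancatelli rearrangement of 5-alkyl-2-furylcarbinols to trans-4-hydroxy-4-alkyl-5-substituted cyclopent-2-enones under ZnCl2 or Dy(OTf)3 catalysis in aqueous media, which has not been shown for a 3-bromofuran or with control of absolute configuration; the bromine is expected only to slow ionisation, an effect offset by the 5-alkyl group. The cyclopentenone ring closes by conrotatory 4π electrocyclisation of the pentadienyl cation (Nazarov mode). C8 and C12 are formed together: with the C7 chain held outside by allylic strain against C10–Br and the C12 hydroxyl outside as in the known rearrangements, conrotation places them trans, and the sense of rotation is set by the 7S silyloxy centre (bonding at C8 anti to the C7–C6 bond), which gives the (1S,2S) ring carrying the C12 configuration of the target. The step needs facial selectivity in the conrotation and capture of the cation by water at C12 ahead of hydride shift from C7 or proton loss at C13; the first rests on the adjacent C7 stereocentre, the minor trans isomer being a diastereomer that is removed by chromatography, and the second on the large excess of water and the weak acidity of the catalyst. Both C8 epimers of 17 give the same cation, and loss of the silyl group under the conditions would do no harm because step 12 removes it.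

Step 12
Reactants: 19 methyl (5Z,7S)-7-[(1S,2S)-4-bromo-2-hydroxy-2-[(Z)-oct-2-en-1-yl]-5-oxocyclopent-3-en-1-yl]-7-[(tert-butyldimethylsilyl)oxy]hept-5-enoate
Product: 20 methyl (5Z,7S)-7-[(1S,2S)-4-bromo-2-hydroxy-2-[(Z)-oct-2-en-1-yl]-5-oxocyclopent-3-en-1-yl]-7-hydroxyhept-5-enoate
Conditions: HF·pyridine, pyridine, THF, 0 °C → rt
Reagents that add atoms: none
Why: Fluoride-mediated desilylation under mildly acidic, buffered conditions removes the secondary silyl ether while avoiding the base that could trigger retro-aldol opening or premature elimination of the β-hydroxy ketone.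

Step 13
Reactants: 20 methyl (5Z,7S)-7-[(1S,2S)-4-bromo-2-hydroxy-2-[(Z)-oct-2-en-1-yl]-5-oxocyclopent-3-en-1-yl]-7-hydroxyhept-5-enoate
Product: 22 bromovulone I [methyl (5Z,7E)-7-[(2R)-4-bromo-2-hydroxy-2-[(Z)-oct-2-en-1-yl]-5-oxocyclopent-3-en-1-ylidene]hept-5-enoate], via C7 mesylate 21 (not isolated)
Conditions: Ms2O (1.2 equiv), Et3N, CH2Cl2, −40 °C; then DBU, −40 → 0 °C
Reagents that add atoms: none
Why: Selective sulfonylation of the secondary allylic alcohol (the hindered tertiary C12–OH should not react at −40 °C) followed by E1cB elimination through the C8 enolate should give the cross-conjugated dienone, with 7E expected to predominate as the thermodynamically preferred geometry (C6 anti to the carbonyl) and as the outcome of anti-elimination from the (7S,8S) isomer, any 7Z isomer being removed by chromatography.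

**Compound list**

1 | 4-bromofuran-2-carbaldehyde | O=Cc1cc(Br)co1 | starting material
2 | (4-bromofuran-2-yl)methanol | OCc1cc(Br)co1 | intermediate
3 | 4-bromo-2-(bromomethyl)furan | BrCc1cc(Br)co1 | intermediate
4 | hept-1-yne | CCCCCC#C | starting material
5 | hept-1-yn-1-ylmagnesium bromide | CCCCCC#C[Mg]Br | intermediate (not isolated)
6 | 4-bromo-2-(oct-2-yn-1-yl)furan | CCCCCC#CCc1cc(Br)co1 | intermediate
7 | 4-bromo-2-[(Z)-oct-2-en-1-yl]furan | CCCCC/C=C\Cc1cc(Br)co1 | intermediate
8 | (4-carboxybutyl)triphenylphosphonium bromide | OC(=O)CCCC[P+](c1ccccc1)(c1ccccc1)c1ccccc1.[Br-] | starting material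
9 | (R)-2,2-dimethyl-1,3-dioxolane-4-carbaldehyde | O=C[C@H]1COC(C)(C)O1 | starting material
10 | sodium 5-(triphenyl-λ5-phosphanylidene)pentanoate | [Na+].[O-]C(=O)CCCC=P(c1ccccc1)(c1ccccc1)c1ccccc1 | intermediate (not isolated)
11 | (5Z)-6-[(4S)-2,2-dimethyl-1,3-dioxolan-4-yl]hex-5-enoic acid | OC(=O)CCC/C=C\[C@H]1COC(C)(C)O1 | intermediate
12 | methyl (5Z,7S)-7,8-dihydroxyoct-5-enoate | COC(=O)CCC/C=C\[C@H](O)CO | intermediate
13 | methyl (5Z,7S)-7,8-bis[(tert-butyldimethylsilyl)oxy]oct-5-enoate | COC(=O)CCC/C=C\[C@H](O[Si](C)(C)C(C)(C)C)CO[Si](C)(C)C(C)(C)C | intermediate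
14 | methyl (5Z,7S)-7-[(tert-butyldimethylsilyl)oxy]-8-hydroxyoct-5-enoate | COC(=O)CCC/C=C\[C@H](O[Si](C)(C)C(C)(C)C)CO | intermediate
15 | methyl (5Z,7S)-7-[(tert-butyldimethylsilyl)oxy]-8-oxooct-5-enoate | COC(=O)CCC/C=C\[C@H](O[Si](C)(C)C(C)(C)C)C=O | intermediate
16 | [3-bromo-5-[(Z)-oct-2-en-1-yl]furan-2-yl]lithium | [Li]c1oc(C/C=C\CCCCC)cc1Br | intermediate (not isolated)
17 | methyl (5Z,7S)-8-[3-bromo-5-[(Z)-oct-2-en-1-yl]furan-2-yl]-7-[(tert-butyldimethylsilyl)oxy]-8-hydroxyoct-5-enoate (C8 epimers) | CCCCC/C=C\Cc1cc(Br)c(o1)C(O)[C@@H](O[Si](C)(C)C(C)(C)C)/C=C\CCCC(=O)OC | intermediate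
18 | methyl (5Z,7S,8Z,10E,14Z)-10-bromo-7-[(tert-butyldimethylsilyl)oxy]-9-hydroxy-12-oxoicosa-5,8,10,14-tetraenoate | CCCCC/C=C\CC(=O)/C=C(Br)\C(O)=C\[C@@H](O[Si](C)(C)C(C)(C)C)/C=C\CCCC(=O)OC | intermediate (not isolated)
19 | methyl (5Z,7S)-7-[(1S,2S)-4-bromo-2-hydroxy-2-[(Z)-oct-2-en-1-yl]-5-oxocyclopent-3-en-1-yl]-7-[(tert-butyldimethylsilyl)oxy]hept-5-enoate | CCCCC/C=C\C[C@@]1(O)C=C(Br)C(=O)[C@H]1[C@@H](O[Si](C)(C)C(C)(C)C)/C=C\CCCC(=O)OC | intermediate
20 | methyl (5Z,7S)-7-[(1S,2S)-4-bromo-2-hydroxy-2-[(Z)-oct-2-en-1-yl]-5-oxocyclopent-3-en-1-yl]-7-hydroxyhept-5-enoate | CCCCC/C=C\C[C@@]1(O)C=C(Br)C(=O)[C@H]1[C@@H](O)/C=C\CCCC(=O)OC | intermediate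
21 | methyl (5Z,7S)-7-[(1S,2S)-4-bromo-2-hydroxy-2-[(Z)-oct-2-en-1-yl]-5-oxocyclopent-3-en-1-yl]-7-(methanesulfonyloxy)hept-5-enoate | CCCCC/C=C\C[C@@]1(O)C=C(Br)C(=O)[C@H]1[C@@H](OS(C)(=O)=O)/C=C\CCCC(=O)OC | intermediate (not isolated)
22 | bromovulone I, methyl (5Z,7E)-7-[(2R)-4-bromo-2-hydroxy-2-[(Z)-oct-2-en-1-yl]-5-oxocyclopent-3-en-1-ylidene]hept-5-enoate | CCCCC/C=C\C[C@@]1(O)C=C(Br)C(=O)/C1=C/C=C\CCCC(=O)OC | target

**Step count**

Total: 13 steps. Longest linear sequence: 9 steps (steps 5–13, from 8 and 9); the furan branch (steps 1–4) joins at step 10.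

**Steps most likely to fail**

Step 11 (the one new-method step). Ionisation of the bromofurylcarbinol may be too slow. The cation may also be diverted by hydride shift from C7 or by proton loss at C13 before water is captured. Conrotation may proceed with poor facial selectivity. The fallback, built on known chemistry, takes the bromine out of the rearrangement and restores it afterwards. Setting out from 17, formate-mediated hydrodebromination (Pd(PPh3)4, HCO2H, Et3N, DMF, 60 °C) would give the bromine-free furylcarbinol methyl (5Z,7S)-7-[(tert-butyldimethylsilyl)oxy]-8-hydroxy-8-[5-[(Z)-oct-2-en-1-yl]furan-2-yl]oct-5-enoate F1. This is a 5-alkyl-2-furylcarbinol of the class for which the Piancatelli rearrangement (ZnCl2 or Dy(OTf)3, aqueous medium) is established. It should give, after chromatographic removal of the other trans diastereomer, the hydroxy enone methyl (5Z,7S)-7-[(tert-butyldimethylsilyl)oxy]-7-[(1S,2R)-2-hydroxy-2-[(Z)-oct-2-en-1-yl]-5-oxocyclopent-3-en-1-yl]hept-5-enoate F2. Weitz–Scheffer epoxidation (t-BuOOH, DBU, CH2Cl2), which touches only the electron-poor ring alkene, would give the 10,11-epoxy ketone F3. HBr in THF should open it at the α-carbon to the 10-bromo-11-hydroxy ketone F4 (not isolated), which loses water to the α-bromo enone. The route is rejoined at 19.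

Step 10. The amide base may also remove a proton from the doubly activated C13 methylene, or the lithiated bromofuran may equilibrate by bromine migration, so that the carbanion forms at the wrong carbon. The fallback generates the carbanion by halogen–lithium exchange instead of deprotonation. Setting out from 7, bromination of the free α-position (NBS, DMF, 0 °C, dark) would give 2,3-dibromo-5-[(Z)-oct-2-en-1-yl]furan F5. n-BuLi (THF, −78 °C) exchanges the α-bromine selectively and much faster than any C–H is removed, giving the same furyllithium 16. Addition to 15 rejoins the route at 17.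

Step 13. A long-lived C8 enolate may lose the sulfonate from either rotamer and give much 7Z isomer. The base may isomerise the 5Z alkene of the dienone, or the tertiary alkoxide may open the ring by retro-aldol cleavage. The fallback abandons the enolate pathway for a concerted anti-dehydration under neutral conditions (Mitsunobu-type dehydration: PPh3, DIAD, THF, 0 °C → rt), which acts only on the secondary alcohol of 20. Because step 11 fixes the C7/C8 relationship as (7S,8S), anti-periplanar loss of C8–H and the C7 oxyphosphonium group maps onto the 7E alkene. Compound 20 is taken directly to 22, and no new isolable compound is made (F0).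

**Further compounds**

F1 | step 11 | methyl (5Z,7S)-7-[(tert-butyldimethylsilyl)oxy]-8-hydroxy-8-[5-[(Z)-oct-2-en-1-yl]furan-2-yl]oct-5-enoate (C8 epimers) | CCCCC/C=C\Cc1ccc(o1)C(O)[C@@H](O[Si](C)(C)C(C)(C)C)/C=C\CCCC(=O)OC
F2 | step 11 | methyl (5Z,7S)-7-[(tert-butyldimethylsilyl)oxy]-7-[(1S,2R)-2-hydroxy-2-[(Z)-oct-2-en-1-yl]-5-oxocyclopent-3-en-1-yl]hept-5-enoate | CCCCC/C=C\C[C@@]1(O)C=CC(=O)[C@H]1[C@@H](O[Si](C)(C)C(C)(C)C)/C=C\CCCC(=O)OC
F3 | step 11 | methyl (5Z,7S)-7-[(tert-butyldimethylsilyl)oxy]-7-[4-hydroxy-4-[(Z)-oct-2-en-1-yl]-2-oxo-6-oxabicyclo[3.1.0]hexan-3-yl]hept-5-enoate (10,11-epoxy ketone; C8 and C12 as in F2, epoxide face not assigned) | CCCCC/C=C\C[C@@]1(O)C2OC2C(=O)[C@H]1[C@@H](O[Si](C)(C)C(C)(C)C)/C=C\CCCC(=O)OC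
F4 | step 11 | methyl (5Z,7S)-7-[4-bromo-2,3-dihydroxy-2-[(Z)-oct-2-en-1-yl]-5-oxocyclopentyl]-7-[(tert-butyldimethylsilyl)oxy]hept-5-enoate (10-bromo-11-hydroxy ketone; C8 and C12 as in F2, C10 and C11 not assigned) | CCCCC/C=C\C[C@@]1(O)C(O)C(Br)C(=O)[C@H]1[C@@H](O[Si](C)(C)C(C)(C)C)/C=C\CCCC(=O)OC
F5 | step 10 | 2,3-dibromo-5-[(Z)-oct-2-en-1-yl]furan | CCCCC/C=C\Cc1cc(Br)c(Br)o1
F0 | step 13 | none | none
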